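**Remarks (assumptions).** The SMILES is read as the tris[(2Z)-2-methylbut-2-enoate] (angelate) of (1R,2R,3S,4R,5S,7S,8S,9R)-3,4,5-trihydroxy-2,6,6,9-tetramethyltricyclo[5.4.0.0^2,8]undecan-11-one. This numbering is used for all tricyclic compounds; primed locants denote the side chain of the monocyclic ones. Angelic anhydride is taken as a purchased starting material.

## Retrosynthetic overview

1. Tris-angelate 34 ⇐ 3,4-diol 5-angelate 33 ⇐ 5-O-angeloyl 3,4-carbonate 32 ⇐ hydroxy carbonate 30 ⇐ epoxy carbonate 26 ⇐ tricyclic enone 23. The C5 ester is made while C5–OH is the only free hydroxyl, the C3 and C4 esters after the carbonate is removed, and the C11 ketone is carried as a malonate carbon.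
2. Key disconnections C11–C1 and C2–C8: the cyclobutane (C1, C2, C8, C7) is closed last, directly after the six-membered ring, in one domino from monocyclic dienone 19 and di-tert-butyl malonate.
3. Enabling feature: C2 (quaternary, methyl-bearing) is α and C1 is β to the C3 oxygen (a ketone at another oxidation level); C1 carries the C11 carbonyl carbon; C8 sits 1,3 to C2 across the C1–C7 bond of the seven-membered ring. A 2-methylcyclohepta-2,6-dienone therefore accepts C11 at C1 and returns its enolate carbon C2 to C8.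
4. Dienone 19 ⇐ Ito–Saegusa ring expansion of a cyclohexadienone adduct; side-chain stereocentres from asymmetric alkenyl conjugate addition (C7), A(1,3)-controlled hydroboration (C9) and Felkin reduction (C8).
5. Ring order: seven-membered ring (step 9), then six-membered ring and cyclobutane (both in step 12).

Key step: step 12

## Route

Step 1
Reactants: 1 prop-2-yn-1-ol
Product: 3 (2Z)-3-iodo-2-methylprop-2-en-1-ol, via alkenylmagnesium alkoxide 2 (not isolated)
Conditions: MeMgBr (2.5 equiv), CuI (copper monoiodide, 10 mol %), Et2O/THF, -10 to 20 °C; then I2, -40 to 0 °C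
Reagents that add atoms: methylmagnesium bromide, C[Mg]Br; iodine, II
Why: Copper-catalysed anti-carbomagnesiation of the propargylic alkoxide (Duboudin–Jousseaume carbometallation) should place methyl on C2 and magnesium on C3 cis to the CH2O arm through a five-membered chelate, and iodinolysis with retention gives the Z-iodoalkene.

Step 2
Reactants: 3 (2Z)-3-iodo-2-methylprop-2-en-1-ol
Product: 4 tert-butyl{[(2Z)-3-iodo-2-methylprop-2-en-1-yl]oxy}dimethylsilane
Conditions: TBSCl, imidazole, DMF, 20 °C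
Reagents that add atoms: tert-butyldimethylsilyl chloride, CC(C)(C)[Si](C)(C)Cl
Why: Imidazole-mediated O-silylation protects the allylic alcohol before halogen–lithium exchange and touches no stereo element.

Step 3
Reactants: 5 4,4-dimethylcyclohex-2-en-1-one
Product: 6 4,4-dimethylcyclohexa-2,5-dien-1-one
Conditions: IBX (2.5 equiv), DMSO/fluorobenzene, 75 °C
Reagents that add atoms: none
Why: IBX dehydrogenation (Nicolaou) of the remaining CH2–CH2 unit next to the carbonyl should give the achiral cross-conjugated dienone, which cannot tautomerise to a phenol because C4 is quaternary.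

Step 4
Reactants: 4 tert-butyl{[(2Z)-3-iodo-2-methylprop-2-en-1-yl]oxy}dimethylsilane; 6 4,4-dimethylcyclohexa-2,5-dien-1-one
Product: 10 {[(3S)-3-[(1Z)-3-{[tert-butyl(dimethyl)silyl]oxy}-2-methylprop-1-en-1-yl]-4,4-dimethylcyclohexa-1,5-dien-1-yl]oxy}trimethylsilane, via alkenyllithium 7 (not isolated), via alkenylalane 8 (not isolated), via aluminium enolate 9 (not isolated)
Conditions: 4, t-BuLi (2.0 equiv), Et2O, -78 °C; Me2AlCl, -78 to -30 °C; 6, copper thiophene-2-carboxylate CuC5H3O2S (5 mol %), (R,S,S)-BINOL bis(1-phenylethyl)phosphoramidite (10 mol %), Et2O, -30 °C; then TMSOTf, Et3N, -30 to 0 °C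
Reagents that add atoms: trimethylsilyl trifluoromethanesulfonate, C[Si](C)(C)OS(=O)(=O)C(F)(F)F
Why: Copper-catalysed asymmetric conjugate addition of an alkenylalane (Alexakis-type desymmetrisation of a 4,4-disubstituted cyclohexadienone) should transfer the alkenyl group with retention of its Z geometry to one enantiotopic face of a β-carbon, the ligand enantiomer being the one chosen to make C3 S, and O-silylation of the aluminium enolate fixes the enol ether regiochemistry.

Step 5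
Reactants: 10 {[(3S)-3-[(1Z)-3-{[tert-butyl(dimethyl)silyl]oxy}-2-methylprop-1-en-1-yl]-4,4-dimethylcyclohexa-1,5-dien-1-yl]oxy}trimethylsilane
Product: 11 {[(5S)-5-[(1Z)-3-{[tert-butyl(dimethyl)silyl]oxy}-2-methylprop-1-en-1-yl]-4,4,7-trimethylbicyclo[4.1.0]hept-2-en-1-yl]oxy}trimethylsilane
Conditions: Et2Zn, CH3CHI2, CH2Cl2, 0 °C
Reagents that add atoms: 1,1-diiodoethane, CC(I)I
Why: Furukawa-modified Simmons–Smith ethylidene transfer should occur at the most electron-rich double bond (the silyl enol ether) and installs the future C2 with its methyl group, the three new cyclopropane centres being erased in step 9.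

Step 6
Reactants: 11 {[(5S)-5-[(1Z)-3-{[tert-butyl(dimethyl)silyl]oxy}-2-methylprop-1-en-1-yl]-4,4,7-trimethylbicyclo[4.1.0]hept-2-en-1-yl]oxy}trimethylsilane
Product: 13 (1R,2R)-3-{[tert-butyl(dimethyl)silyl]oxy}-2-methyl-1-[(5S)-4,4,7-trimethyl-1-(trimethylsilyloxy)bicyclo[4.1.0]hept-2-en-5-yl]propan-1-ol, via alkylborane 12 (not isolated)
Conditions: BH3·THF (1.0 equiv), THF, 0 °C; then NaBO3·4H2O, H2O, 20 °C
Reagents that add atoms: sodium perborate, [Na+].[O-]OB=O
Why: Hydroboration–oxidation should be governed by A(1,3) strain, the allylic C–H of the ring carbon eclipsing the Z-olefin so that borane adds syn from the face opposite the quaternary C4 with boron on the less substituted carbon, which sets the methyl-bearing C2′ (R) for good and gives the C1′ carbinol as the epimer that steps 7 and 8 correct, while the ring olefin flanked by two quaternary carbons is expected to react more slowly.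

Step 7
Reactants: 13 (1R,2R)-3-{[tert-butyl(dimethyl)silyl]oxy}-2-methyl-1-[(5S)-4,4,7-trimethyl-1-(trimethylsilyloxy)bicyclo[4.1.0]hept-2-en-5-yl]propan-1-ol
Product: 14 (2R)-3-{[tert-butyl(dimethyl)silyl]oxy}-2-methyl-1-[(5S)-4,4,7-trimethyl-1-(trimethylsilyloxy)bicyclo[4.1.0]hept-2-en-5-yl]propan-1-one
Conditions: Dess–Martin periodinane, NaHCO3, CH2Cl2, 0 °C
Reagents that add atoms: none
Why: Dess–Martin oxidation under buffered, non-enolising conditions should convert the carbinol into the ketone without epimerising the two α-stereocentres.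

Step 8
Reactants: 14 (2R)-3-{[tert-butyl(dimethyl)silyl]oxy}-2-methyl-1-[(5S)-4,4,7-trimethyl-1-(trimethylsilyloxy)bicyclo[4.1.0]hept-2-en-5-yl]propan-1-one
Product: 15 (1S,2R)-3-{[tert-butyl(dimethyl)silyl]oxy}-2-methyl-1-[(5S)-4,4,7-trimethyl-1-(trimethylsilyloxy)bicyclo[4.1.0]hept-2-en-5-yl]propan-1-ol
Conditions: LiBH(s-Bu)3, THF, -78 °C
Reagents that add atoms: none
Why: Felkin–Anh reduction with the bulky hydride is matched on both sides, hydride attacking anti to the ring branch that carries the quaternary carbon and anti to the CH2OTBS arm, and should give the (1′S)-alcohol whose oxygen lies trans to the ring branch and cis to the methyl group once the six-membered ring is closed.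

Step 9
Reactants: 15 (1S,2R)-3-{[tert-butyl(dimethyl)silyl]oxy}-2-methyl-1-[(5S)-4,4,7-trimethyl-1-(trimethylsilyloxy)bicyclo[4.1.0]hept-2-en-5-yl]propan-1-ol
Product: 17 (4S)-4-[(1S,2R)-3-{[tert-butyl(dimethyl)silyl]oxy}-1-hydroxy-2-methylpropyl]-2,5,5-trimethylcyclohepta-2,6-dien-1-one, via chloro ketone 16 (not isolated)
Conditions: FeCl3 (2.2 equiv), DMF, 0 °C; then NaOAc, MeOH, 60 °C
Reagents that add atoms: none
Why: Ito–Saegusa ring expansion (single-electron oxidation of the siloxycyclopropane by FeCl3, β-scission of the internal cyclopropane bond, chlorine transfer and E1cB loss of HCl) should give the 2-methylcyclohepta-2,6-dienone with all side-chain stereocentres untouched.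

Step 10
Reactants: 17 (4S)-4-[(1S,2R)-3-{[tert-butyl(dimethyl)silyl]oxy}-1-hydroxy-2-methylpropyl]-2,5,5-trimethylcyclohepta-2,6-dien-1-one
Product: 18 (1S,2R)-3-{[tert-butyl(dimethyl)silyl]oxy}-2-methyl-1-[(1S)-3,7,7-trimethyl-4-oxocyclohepta-2,5-dien-1-yl]propyl 4-methylbenzenesulfonate
Conditions: TsCl, DMAP, Et3N, CH2Cl2, 20 °C
Reagents that add atoms: 4-methylbenzenesulfonyl chloride, Cc1ccc(cc1)S(Cl)(=O)=O
Why: DMAP-catalysed sulfonylation proceeds with retention and turns C1′ into the electrophile of the key step, a tosylate being chosen because it has no acidic α-hydrogen.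

Step 11
Reactants: 18 (1S,2R)-3-{[tert-butyl(dimethyl)silyl]oxy}-2-methyl-1-[(1S)-3,7,7-trimethyl-4-oxocyclohepta-2,5-dien-1-yl]propyl 4-methylbenzenesulfonate
Product: 19 (1S,2S)-3-bromo-2-methyl-1-[(1S)-3,7,7-trimethyl-4-oxocyclohepta-2,5-dien-1-yl]propyl 4-methylbenzenesulfonate
Conditions: Ph3PBr2, CH2Cl2, 0 to 20 °C
Reagents that add atoms: dibromotriphenylphosphorane, BrP(Br)(c1ccccc1)(c1ccccc1)c1ccccc1
Why: Dibromotriphenylphosphorane should convert the primary silyl ether directly into the bromide through an alkoxyphosphonium salt (Appel-type SN2 at the primary carbon) and leave the hindered secondary tosylate.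

Step 12
Reactants: 19 (1S,2S)-3-bromo-2-methyl-1-[(1S)-3,7,7-trimethyl-4-oxocyclohepta-2,5-dien-1-yl]propyl 4-methylbenzenesulfonate; 20 di-tert-butyl propanedioate
Product: 23 di-tert-butyl (1R,2R,7S,8S,9R)-2,6,6,9-tetramethyl-3-oxotricyclo[5.4.0.0^2,8]undec-4-ene-11,11-dicarboxylate, via alkylated malonate 21 (not isolated), via potassium enolate 22 (not isolated)
Conditions: 20, NaH (1.05 equiv), DMF, 0 °C; 19, 40 °C; then t-BuOK (1.1 equiv), THF, 0 to 50 °C
Reagents that add atoms: none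
Why: Sodium di-tert-butyl malonate first displaces the primary bromide (SN2) to give 21, whose anion (formed with t-BuOK) adds reversibly in a 6-exo-trig Michael reaction to the β-carbon of the 2-methyl enone, which closes the six-membered ring and generates the α-methyl enolate 22 regiospecifically, and this enolate then closes the cyclobutane by 4-exo-tet displacement of the secondary tosylate. The closest known reaction types are the Michael-initiated ring closure of malonates and the intramolecular ketone-enolate alkylation of cis-fused keto tosylates used for the cyclobutane of copaene. The ring-fusion centre C1 is set under Curtin–Hammett control, because the Michael step is reversible and only the cis-fused enolate can reach the tosylate carbon; the quaternary C2 follows from intramolecular delivery of C8 to the only accessible enolate face; C8 is inverted (stereospecific SN2) from the (1′S)-tosylate fixed in step 8; C11 is not stereogenic. The step needs C- over O-alkylation and substitution over elimination: the enolate oxygen is held by the ring trans to the carbon that carries the side chain, the dienone has no α-hydrogen and C6 is quaternary so that 22 is the only enolate available, and the strong base is added only when the malonate C–H (the most acidic site) is present so that the γ-hydrogen next to the tosylate is not removed.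

Step 13
Reactants: 23 di-tert-butyl (1R,2R,7S,8S,9R)-2,6,6,9-tetramethyl-3-oxotricyclo[5.4.0.0^2,8]undec-4-ene-11,11-dicarboxylate
Product: 24 di-tert-butyl (1R,2R,3R,7S,8S,9R)-3-hydroxy-2,6,6,9-tetramethyltricyclo[5.4.0.0^2,8]undec-4-ene-11,11-dicarboxylate
Conditions: (S)-2-methyl-CBS-oxazaborolidine (1.0 equiv), BH3·SMe2, THF, -20 °C
Reagents that add atoms: none
Why: Corey–Bakshi–Shibata reduction is reagent-controlled, which is needed because the two faces of this carbonyl are nearly equivalent in the pseudo-symmetric bicyclo[4.1.1] substructure, and with the quaternary C2 as the large group the (S)-catalyst should give the (3R)-allylic alcohol.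

Step 14
Reactants: 24 di-tert-butyl (1R,2R,3R,7S,8S,9R)-3-hydroxy-2,6,6,9-tetramethyltricyclo[5.4.0.0^2,8]undec-4-ene-11,11-dicarboxylate
Product: 25 di-tert-butyl (1R,2R,3R,7S,8S,9R)-3-[(tert-butoxycarbonyl)oxy]-2,6,6,9-tetramethyltricyclo[5.4.0.0^2,8]undec-4-ene-11,11-dicarboxylate
Conditions: Boc2O, DMAP (cat.), MeCN, 20 °C
Reagents that add atoms: di-tert-butyl dicarbonate, CC(C)(C)OC(=O)OC(=O)OC(C)(C)C
Why: DMAP-catalysed acylation installs the tert-butyl carbonate that later delivers oxygen to C4 and meanwhile shields the syn face of the olefin.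

Step 15
Reactants: 25 di-tert-butyl (1R,2R,3R,7S,8S,9R)-3-[(tert-butoxycarbonyl)oxy]-2,6,6,9-tetramethyltricyclo[5.4.0.0^2,8]undec-4-ene-11,11-dicarboxylate
Product: 26 di-tert-butyl (1R,2R,3S,7S,8S,9R)-3-[(tert-butoxycarbonyl)oxy]-4,5-epoxy-2,6,6,9-tetramethyltricyclo[5.4.0.0^2,8]undecane-11,11-dicarboxylate (oxirane oxygen anti to the C3 oxygen)
Conditions: mCPBA, NaHCO3, CH2Cl2, 0 °C
Reagents that add atoms: 3-chloroperoxybenzoic acid, OOC(=O)c1cccc(Cl)c1
Why: Prilezhaev epoxidation of the allylic carbonate should take place on the olefin face anti to the bulky carbonate, which puts the C5 oxygen in its final configuration.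

Step 16
Reactants: 26 di-tert-butyl (1R,2R,3S,7S,8S,9R)-3-[(tert-butoxycarbonyl)oxy]-4,5-epoxy-2,6,6,9-tetramethyltricyclo[5.4.0.0^2,8]undecane-11,11-dicarboxylate
Product: 28 (1R,2R,3S,4R,5S,7S,8S,9R)-5-hydroxy-2,6,6,9-tetramethyl-3,4-(carbonyldioxy)tricyclo[5.4.0.0^2,8]undecane-11,11-dicarboxylic acid, via carbonate diester 27 (not isolated)
Conditions: BF3·OEt2, CH2Cl2, -40 to 0 °C; then CF3CO2H, 20 °C
Reagents that add atoms: none
Why: Lewis acid-promoted 5-exo opening of the epoxide by the carbonate carbonyl oxygen with loss of 2-methylpropene (neighbouring-group participation of a tert-butyl carbonate) inverts C4, so that the C3 and C4 oxygens become cis and the C5 hydroxyl trans, and trifluoroacetic acid then cleaves both tert-butyl esters.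

Step 17
Reactants: 28 (1R,2R,3S,4R,5S,7S,8S,9R)-5-hydroxy-2,6,6,9-tetramethyl-3,4-(carbonyldioxy)tricyclo[5.4.0.0^2,8]undecane-11,11-dicarboxylic acid
Product: 30 (1R,2R,3S,4R,5S,7S,8S,9R)-5-hydroxy-2,6,6,9-tetramethyl-3,4-(carbonyldioxy)tricyclo[5.4.0.0^2,8]undecan-11-one, via geminal diacetate 29 (not isolated)
Conditions: Pb(OAc)4 (2.5 equiv), pyridine, benzene, 50 °C; then 1 M HCl, THF, 20 °C
Reagents that add atoms: lead tetraacetate, CC(=O)O[Pb](OC(C)=O)(OC(C)=O)OC(C)=O
Why: Oxidative bisdecarboxylation of the disubstituted malonic acid with lead tetraacetate gives the geminal diacetate, whose hydrolysis unveils the C11 ketone, while the 3,4-diol is protected as the carbonate against glycol cleavage.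

Step 18
Reactants: 30 (1R,2R,3S,4R,5S,7S,8S,9R)-5-hydroxy-2,6,6,9-tetramethyl-3,4-(carbonyldioxy)tricyclo[5.4.0.0^2,8]undecan-11-one; 31 (2Z)-2-methylbut-2-enoic anhydride (angelic anhydride)
Product: 32 (1R,2R,3S,4R,5S,7S,8S,9R)-2,6,6,9-tetramethyl-11-oxo-3,4-(carbonyldioxy)tricyclo[5.4.0.0^2,8]undecan-5-yl (2Z)-2-methylbut-2-enoate
Conditions: 31 (3 equiv), Cs2CO3 (3 equiv), MeCN, 20 to 40 °C
Reagents that add atoms: none
Why: Carbonate-mediated acylation by the symmetrical anhydride without a nucleophilic acyl-transfer catalyst should esterify the neopentylic C5 hydroxyl, the only free hydroxyl at this stage, with retention of the Z geometry of the angeloyl group and without opening the cyclic carbonate.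

Step 19
Reactants: 32 (1R,2R,3S,4R,5S,7S,8S,9R)-2,6,6,9-tetramethyl-11-oxo-3,4-(carbonyldioxy)tricyclo[5.4.0.0^2,8]undecan-5-yl (2Z)-2-methylbut-2-enoate
Product: 33 (1R,2R,3S,4S,5S,7S,8S,9R)-3,4-dihydroxy-2,6,6,9-tetramethyl-11-oxotricyclo[5.4.0.0^2,8]undecan-5-yl (2Z)-2-methylbut-2-enoate (C4 is unchanged in space; only its descriptor changes with the substituent ranking)
Conditions: K2CO3 (0.1 equiv), MeOH, 0 °C, stopped when 32 is consumed
Reagents that add atoms: none
Why: Base-catalysed methanolysis of the strained five-membered cyclic carbonate should be much faster than transesterification of the α-branched conjugated ester on the neopentylic C5 oxygen, so that the cis-3,4-diol is released with the angelate and all stereocentres intact.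

Step 20
Reactants: 33 (1R,2R,3S,4S,5S,7S,8S,9R)-3,4-dihydroxy-2,6,6,9-tetramethyl-11-oxotricyclo[5.4.0.0^2,8]undecan-5-yl (2Z)-2-methylbut-2-enoate; 31 (2Z)-2-methylbut-2-enoic anhydride (angelic anhydride)
Product: 34 (1R,2R,3S,4R,5S,7S,8S,9R)-2,6,6,9-tetramethyl-11-oxotricyclo[5.4.0.0^2,8]undecane-3,4,5-triyl tris[(2Z)-2-methylbut-2-enoate]
Conditions: 31 (5 equiv), Cs2CO3 (5 equiv), MeCN, 20 to 40 °C
Reagents that add atoms: none
Why: The same catalyst-free, carbonate-mediated acylation, run with excess anhydride so that each anhydride molecule delivers one acyl group and releases angelic acid, should esterify both remaining secondary hydroxyl groups (C4 and the neopentylic C3) without Z-to-E isomerisation of any of the three angeloyl groups.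

## Compound list

1 | prop-2-yn-1-ol | OCC#C | starting material
2 | bromomagnesium (2Z)-3-(bromomagnesio)-2-methylprop-2-en-1-olate | Br[Mg]/C=C(/C)CO[Mg]Br | intermediate
3 | (2Z)-3-iodo-2-methylprop-2-en-1-ol | I/C=C(/C)CO | intermediate
4 | tert-butyl{[(2Z)-3-iodo-2-methylprop-2-en-1-yl]oxy}dimethylsilane | I/C=C(/C)CO[Si](C)(C)C(C)(C)C | intermediate
5 | 4,4-dimethylcyclohex-2-en-1-one | CC1(C)CCC(=O)C=C1 | starting material
6 | 4,4-dimethylcyclohexa-2,5-dien-1-one | CC1(C)C=CC(=O)C=C1 | intermediate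
7 | [(1Z)-3-{[tert-butyl(dimethyl)silyl]oxy}-2-methylprop-1-en-1-yl]lithium | [Li]/C=C(/C)CO[Si](C)(C)C(C)(C)C | intermediate
8 | [(1Z)-3-{[tert-butyl(dimethyl)silyl]oxy}-2-methylprop-1-en-1-yl]dimethylalumane | C[Al](C)/C=C(/C)CO[Si](C)(C)C(C)(C)C | intermediate
9 | dimethylaluminium (3S)-3-[(1Z)-3-{[tert-butyl(dimethyl)silyl]oxy}-2-methylprop-1-en-1-yl]-4,4-dimethylcyclohexa-1,5-dien-1-olate | C[Al](C)OC1=C[C@H](/C=C(/C)CO[Si](C)(C)C(C)(C)C)C(C)(C)C=C1 | intermediate
10 | {[(3S)-3-[(1Z)-3-{[tert-butyl(dimethyl)silyl]oxy}-2-methylprop-1-en-1-yl]-4,4-dimethylcyclohexa-1,5-dien-1-yl]oxy}trimethylsilane | C[Si](C)(C)OC1=C[C@H](/C=C(/C)CO[Si](C)(C)C(C)(C)C)C(C)(C)C=C1 | intermediate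
11 | {[(5S)-5-[(1Z)-3-{[tert-butyl(dimethyl)silyl]oxy}-2-methylprop-1-en-1-yl]-4,4,7-trimethylbicyclo[4.1.0]hept-2-en-1-yl]oxy}trimethylsilane (mixture at C1, C6, C7) | CC1C2[C@H](/C=C(/C)CO[Si](C)(C)C(C)(C)C)C(C)(C)C=CC12O[Si](C)(C)C | intermediate
12 | {(1R,2S)-3-{[tert-butyl(dimethyl)silyl]oxy}-2-methyl-1-[(5S)-4,4,7-trimethyl-1-(trimethylsilyloxy)bicyclo[4.1.0]hept-2-en-5-yl]propyl}borane | CC1C2[C@H]([C@@H](B)[C@H](C)CO[Si](C)(C)C(C)(C)C)C(C)(C)C=CC12O[Si](C)(C)C | intermediate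
13 | (1R,2R)-3-{[tert-butyl(dimethyl)silyl]oxy}-2-methyl-1-[(5S)-4,4,7-trimethyl-1-(trimethylsilyloxy)bicyclo[4.1.0]hept-2-en-5-yl]propan-1-ol | CC1C2[C@H]([C@@H](O)[C@H](C)CO[Si](C)(C)C(C)(C)C)C(C)(C)C=CC12O[Si](C)(C)C | intermediate
14 | (2R)-3-{[tert-butyl(dimethyl)silyl]oxy}-2-methyl-1-[(5S)-4,4,7-trimethyl-1-(trimethylsilyloxy)bicyclo[4.1.0]hept-2-en-5-yl]propan-1-one | CC1C2[C@H](C(=O)[C@H](C)CO[Si](C)(C)C(C)(C)C)C(C)(C)C=CC12O[Si](C)(C)C | intermediate
15 | (1S,2R)-3-{[tert-butyl(dimethyl)silyl]oxy}-2-methyl-1-[(5S)-4,4,7-trimethyl-1-(trimethylsilyloxy)bicyclo[4.1.0]hept-2-en-5-yl]propan-1-ol | CC1C2[C@H]([C@H](O)[C@H](C)CO[Si](C)(C)C(C)(C)C)C(C)(C)C=CC12O[Si](C)(C)C | intermediate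
16 | 4-[(1R,2R)-3-{[tert-butyl(dimethyl)silyl]oxy}-1-hydroxy-2-methylpropyl]-3-chloro-2,5,5-trimethylcyclohept-6-en-1-one (C4 as in 15; C2 and C3 epimers) | CC1C(Cl)[C@H]([C@H](O)[C@H](C)CO[Si](C)(C)C(C)(C)C)C(C)(C)C=CC1=O | intermediate
17 | (4S)-4-[(1S,2R)-3-{[tert-butyl(dimethyl)silyl]oxy}-1-hydroxy-2-methylpropyl]-2,5,5-trimethylcyclohepta-2,6-dien-1-one | CC1=C[C@H]([C@H](O)[C@H](C)CO[Si](C)(C)C(C)(C)C)C(C)(C)C=CC1=O | intermediate
18 | (1S,2R)-3-{[tert-butyl(dimethyl)silyl]oxy}-2-methyl-1-[(1S)-3,7,7-trimethyl-4-oxocyclohepta-2,5-dien-1-yl]propyl 4-methylbenzenesulfonate | CC1=C[C@H]([C@H](OS(=O)(=O)c2ccc(C)cc2)[C@H](C)CO[Si](C)(C)C(C)(C)C)C(C)(C)C=CC1=O | intermediate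
19 | (1S,2S)-3-bromo-2-methyl-1-[(1S)-3,7,7-trimethyl-4-oxocyclohepta-2,5-dien-1-yl]propyl 4-methylbenzenesulfonate | CC1=C[C@H]([C@H](OS(=O)(=O)c2ccc(C)cc2)[C@H](C)CBr)C(C)(C)C=CC1=O | intermediate
20 | di-tert-butyl propanedioate | CC(C)(C)OC(=O)CC(=O)OC(C)(C)C | starting material
21 | di-tert-butyl 2-[(2R,3R)-2-methyl-3-{[(4-methylphenyl)sulfonyl]oxy}-3-[(1S)-3,7,7-trimethyl-4-oxocyclohepta-2,5-dien-1-yl]propyl]propanedioate | CC1=C[C@H]([C@H](OS(=O)(=O)c2ccc(C)cc2)[C@H](C)CC(C(=O)OC(C)(C)C)C(=O)OC(C)(C)C)C(C)(C)C=CC1=O | intermediate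
22 | potassium 11,11-bis(tert-butoxycarbonyl)-2,6,6,9-tetramethyl-8-{[(4-methylphenyl)sulfonyl]oxy}bicyclo[5.4.0]undeca-2,4-dien-3-olate (cis-fused at C1–C7; configuration as in the SMILES) | [K+].[O-]C1=C(C)[C@@H]2C(C(=O)OC(C)(C)C)(C(=O)OC(C)(C)C)C[C@@H](C)[C@@H](OS(=O)(=O)c3ccc(C)cc3)[C@@H]2C(C)(C)C=C1 | intermediate
23 | di-tert-butyl (1R,2R,7S,8S,9R)-2,6,6,9-tetramethyl-3-oxotricyclo[5.4.0.0^2,8]undec-4-ene-11,11-dicarboxylate | C1=CC(C)(C)[C@H]2[C@@H]3[C@H](C)CC(C(=O)OC(C)(C)C)(C(=O)OC(C)(C)C)[C@H]2[C@]3(C)C1=O | intermediate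
24 | di-tert-butyl (1R,2R,3R,7S,8S,9R)-3-hydroxy-2,6,6,9-tetramethyltricyclo[5.4.0.0^2,8]undec-4-ene-11,11-dicarboxylate | C1=CC(C)(C)[C@H]2[C@@H]3[C@H](C)CC(C(=O)OC(C)(C)C)(C(=O)OC(C)(C)C)[C@H]2[C@]3(C)[C@@H]1O | intermediate
25 | di-tert-butyl (1R,2R,3R,7S,8S,9R)-3-[(tert-butoxycarbonyl)oxy]-2,6,6,9-tetramethyltricyclo[5.4.0.0^2,8]undec-4-ene-11,11-dicarboxylate | C1=CC(C)(C)[C@H]2[C@@H]3[C@H](C)CC(C(=O)OC(C)(C)C)(C(=O)OC(C)(C)C)[C@H]2[C@]3(C)[C@@H]1OC(=O)OC(C)(C)C | intermediate
26 | di-tert-butyl (1R,2R,3S,7S,8S,9R)-3-[(tert-butoxycarbonyl)oxy]-4,5-epoxy-2,6,6,9-tetramethyltricyclo[5.4.0.0^2,8]undecane-11,11-dicarboxylate (oxirane oxygen anti to the C3 oxygen) | O2[C@H]1[C@@H]2C(C)(C)[C@H]3[C@@H]4[C@H](C)CC(C(=O)OC(C)(C)C)(C(=O)OC(C)(C)C)[C@H]3[C@]4(C)[C@@H]1OC(=O)OC(C)(C)C | intermediate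
27 | di-tert-butyl (1R,2R,3S,4R,5S,7S,8S,9R)-5-hydroxy-2,6,6,9-tetramethyl-3,4-(carbonyldioxy)tricyclo[5.4.0.0^2,8]undecane-11,11-dicarboxylate | O=C1O[C@@H]2[C@@H](O)C(C)(C)[C@H]3[C@@H]4[C@H](C)CC(C(=O)OC(C)(C)C)(C(=O)OC(C)(C)C)[C@H]3[C@]4(C)[C@@H]2O1 | intermediate
28 | (1R,2R,3S,4R,5S,7S,8S,9R)-5-hydroxy-2,6,6,9-tetramethyl-3,4-(carbonyldioxy)tricyclo[5.4.0.0^2,8]undecane-11,11-dicarboxylic acid | O=C1O[C@@H]2[C@@H](O)C(C)(C)[C@H]3[C@@H]4[C@H](C)CC(C(=O)O)(C(=O)O)[C@H]3[C@]4(C)[C@@H]2O1 | intermediate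
29 | (1R,2R,3S,4R,5S,7S,8S,9R)-5-hydroxy-2,6,6,9-tetramethyl-3,4-(carbonyldioxy)tricyclo[5.4.0.0^2,8]undecane-11,11-diyl diacetate | O=C1O[C@@H]2[C@@H](O)C(C)(C)[C@H]3[C@@H]4[C@H](C)CC(OC(C)=O)(OC(C)=O)[C@H]3[C@]4(C)[C@@H]2O1 | intermediate
30 | (1R,2R,3S,4R,5S,7S,8S,9R)-5-hydroxy-2,6,6,9-tetramethyl-3,4-(carbonyldioxy)tricyclo[5.4.0.0^2,8]undecan-11-one | O=C1O[C@@H]2[C@@H](O)C(C)(C)[C@H]3[C@@H]4[C@H](C)CC(=O)[C@H]3[C@]4(C)[C@@H]2O1 | intermediate
31 | (2Z)-2-methylbut-2-enoic anhydride (angelic anhydride) | C/C=C(/C)C(=O)OC(=O)/C(C)=C\C | starting material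
32 | (1R,2R,3S,4R,5S,7S,8S,9R)-2,6,6,9-tetramethyl-11-oxo-3,4-(carbonyldioxy)tricyclo[5.4.0.0^2,8]undecan-5-yl (2Z)-2-methylbut-2-enoate | O=C1O[C@@H]2[C@@H](OC(=O)/C(C)=C\C)C(C)(C)[C@H]3[C@@H]4[C@H](C)CC(=O)[C@H]3[C@]4(C)[C@@H]2O1 | intermediate
33 | (1R,2R,3S,4S,5S,7S,8S,9R)-3,4-dihydroxy-2,6,6,9-tetramethyl-11-oxotricyclo[5.4.0.0^2,8]undecan-5-yl (2Z)-2-methylbut-2-enoate | O[C@@H]1[C@@H](OC(=O)/C(C)=C\C)C(C)(C)[C@H]2[C@@H]3[C@H](C)CC(=O)[C@H]2[C@]3(C)[C@@H]1O | intermediate
34 | (1R,2R,3S,4R,5S,7S,8S,9R)-2,6,6,9-tetramethyl-11-oxotricyclo[5.4.0.0^2,8]undecane-3,4,5-triyl tris[(2Z)-2-methylbut-2-enoate] (CNP0138097.1) | C/C=C(/C)C(=O)O[C@@H]1[C@@H](OC(=O)/C(C)=C\C)C(C)(C)[C@H]2[C@@H]3[C@H](C)CC(=O)[C@H]2[C@]3(C)[C@@H]1OC(=O)/C(C)=C\C | target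

## Summary

Total step count: 20
Longest linear sequence: 19 steps (1 to 34: steps 1, 2 and 4–20)

## Steps most likely to fail

**Step 12 (key domino).** The enolate may be protonated before the four-membered ring closes, or the secondary tosylate may be lost by elimination, so that the sequence stops at the bicyclic stage. Fallback: setting out from 19 (with 20), Cs2CO3 in MeCN at 20 °C should effect only alkylation and Michael addition and give, after proton transfer, the neutral cis-fused di-tert-butyl 2,6,6,9-tetramethyl-3-oxo-8-(tosyloxy)bicyclo[5.4.0]undec-4-ene-11,11-dicarboxylate F1. F1 is isolated and equilibrated, and the cyclobutane is then closed in a separate thermodynamic enolate alkylation under the conditions used for copaene (NaCH2S(O)CH3, DMSO, 60 °C). The route is rejoined at 23.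

**Step 4 (asymmetric alkenyl transfer).** Possible failures are poor discrimination of the enantiotopic faces, 1,2-addition, or loss of the Z geometry during the lithium–aluminium–copper relay. Fallback: setting out from 4, iodine–lithium exchange (t-BuLi), B(Oi-Pr)3 and aqueous HCl give [(1Z)-3-{[tert-butyl(dimethyl)silyl]oxy}-2-methylprop-1-en-1-yl]boronic acid F2. Rhodium-catalysed Hayashi–Miyaura addition of F2 to 6 ([Rh(cod)Cl]2, (R)-BINAP, KOH, dioxane/H2O, 50 °C) gives (5R)-5-[(1Z)-3-{[tert-butyl(dimethyl)silyl]oxy}-2-methylprop-1-en-1-yl]-4,4-dimethylcyclohex-2-en-1-one F3. Kinetic enolisation of its only enolisable CH2 (LiN(i-Pr)2, TMSCl, THF, -78 °C) rejoins the route at 10.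

**Step 17 (oxidative bisdecarboxylation).** The free C5 carbinol may be oxidised, or the second decarboxylation may remain incomplete. Fallback: setting out from 28, anodic (Hofer–Moest) bisdecarboxylation in methanol (Pt electrodes, Et3N, 0 °C) gives the dimethyl ketal (1R,2R,3S,4R,5S,7S,8S,9R)-5-hydroxy-11,11-dimethoxy-2,6,6,9-tetramethyl-3,4-(carbonyldioxy)tricyclo[5.4.0.0^2,8]undecane F4. Hydrolysis of F4 with 1 M HCl in THF rejoins the route at 30.

Further compounds
F1 | step 12 | di-tert-butyl 2,6,6,9-tetramethyl-3-oxo-8-{[(4-methylphenyl)sulfonyl]oxy}bicyclo[5.4.0]undec-4-ene-11,11-dicarboxylate (cis-fused, C2 epimers) | O=C1C(C)[C@@H]2C(C(=O)OC(C)(C)C)(C(=O)OC(C)(C)C)C[C@@H](C)[C@@H](OS(=O)(=O)c3ccc(C)cc3)[C@@H]2C(C)(C)C=C1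
F2 | step 4 | [(1Z)-3-{[tert-butyl(dimethyl)silyl]oxy}-2-methylprop-1-en-1-yl]boronic acid | OB(O)/C=C(/C)CO[Si](C)(C)C(C)(C)C
F3 | step 4 | (5R)-5-[(1Z)-3-{[tert-butyl(dimethyl)silyl]oxy}-2-methylprop-1-en-1-yl]-4,4-dimethylcyclohex-2-en-1-one | O=C1C[C@H](/C=C(/C)CO[Si](C)(C)C(C)(C)C)C(C)(C)C=C1
F4 | step 17 | (1R,2R,3S,4R,5S,7S,8S,9R)-5-hydroxy-11,11-dimethoxy-2,6,6,9-tetramethyl-3,4-(carbonyldioxy)tricyclo[5.4.0.0^2,8]undecane | O=C1O[C@@H]2[C@@H](O)C(C)(C)[C@H]3[C@@H]4[C@H](C)CC(OC)(OC)[C@H]3[C@]4(C)[C@@H]2O1
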